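## Structural features

Ineupatorolide A is a germacrane-type sesquiterpenoid: a ten-membered carbocycle (C1–C10) with an α-methylene-γ-butyrolactone (C11, C12, C13, ring oxygen on C8) trans-fused across C7–C8. Four stereocentres are contiguous: C7 (ring-fusion CH), C8 (lactone O–CH), C9 (secondary ester) and C10 (tertiary carbinol with a methyl group). A fifth, the methyl-bearing C4, stands alone next to the C5 ketone, and the (R)-2-methylbutanoyl group on O9 carries a sixth. The fragile groups are the exocyclic enoate (Michael acceptor, lost on hydrogenation), C4 (α to the ketone, epimerisable), the α-centre of the ester, and the tertiary C10 hydroxyl beside an acyloxy group. The real difficulty is to close the ten-membered ring while fixing C7–C10 relative to each other and to the remote C4, because a cyclodecane offers no dependable facial bias. The key step exploits the 1,6-relationship of the two oxygenated carbons C5 and C10. They become the bridgeheads of a bicyclo[4.4.1]undecan-11-one, so the perimeter is built as two rigid seven-membered rings (ring A: C10, C1–C5; ring B: C5–C10) in one [6+4] event. The bridge carbon is later replaced by the C10 hydroxyl and cut away from C5.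

## Logic of the disconnections

38 ⇒ 36 + 37. The O9–acyl bond is cut first. The ester and its α-centre are the most fragile part, and 37 is a purchasable single enantiomer. The forward step must acylate a hindered secondary hydroxyl beside a free tertiary one, without a base that could epimerise C4 or the acyl α-centre.

36 ⇒ 35 ⇒ 34. The O9 ether and the C5 oxidation level are traced back. C5 stays a carbinol until after the last strongly basic step, so C4 is never α to a carbonyl in base. The O9 group must come off without hydrogenolysis (the C11=C13 bond would be reduced), hence a 4-methoxy-α-methylbenzyl ether cleaved by DDQ. The same group serves as the chiral auxiliary of the key step.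

34 ⇒ 31. The C11=C13 bond is cut. The Michael acceptor is made as the last C–C bond, which requires a lactone enolate and therefore no ketone in the molecule.

31 ⇒ 28 ⇒ 26 ⇒ 25. The C5 oxygen is traced to a carboxyl carbon (C5–C bond, decarboxylative hydroxylation). The carboxyl and O10 are joined as a bridging lactone (acyl–O bond, saponification), and the lactone is traced to a bridging ketone (C10–O bond, Baeyer–Villiger). The ten-membered ring becomes a rigid bicycle and the C10 carbinol becomes a quaternary carbon of fixed configuration. The forward step needs migration of C10, not C5, with retention, and a substrate free of C=C bonds.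

25 ⇒ 23 ⇒ 22 ⇒ 20. The lactone C12–O8 bond and then O8–C8 and H–C7 are removed, leaving the C7=C8 bond. In the bicycle one face of this alkene is screened by the carbonyl bridge, so syn addition of H and OH from the other face sets C7 and C8 together. The alkene must be the only C=C left, and borane must prefer it to the hindered ketone.

20 ⇒ 19 ⇒ 16 ⇒ 14. The C4–H bond is the point where a simpler plan would fail. In 14 the C10–C9 and C5–C6 bonds stand axial on one face of the ring A diene, so reagents add from the bridge face. Direct hydrogenation would place the C4 hydrogen on that face and give the C4 epimer of 38. The hydrogen is therefore carried across the ring: OH is added to C2 on the bridge face and then transposed to C4 with inversion of face. This costs one step more than exhaustive reduction and makes C4 a designed centre.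

14 ⇒ 5 + 13. The C9–C10 and C5–C6 bonds are cut (retro-[6+4]). Two rings, two skeletal bonds and three stereocentres go back to a planar tropone and an acyclic diene. The forward step must be [6+4] rather than [4+2], head-to-head, exo, and face-selective on the diene.

13 ⇒ 11 + 7; 11 ⇒ 8; 7 ⇒ 6. The diene is cut at its central C–C bond into an E-alkoxyvinyl unit and a 2-bromoalkene. Cross-coupling fixes the E geometry that exo selectivity needs, where an alkoxymethylene Wittig reaction would give E/Z mixtures. The chiral alkoxy group comes unchanged from 8.

5 ⇒ 3 ⇒ 1. The tropone is traced to the saturated seven-membered ketone and, by removal of one ring carbon, to a symmetrical cyclohexanone. Either α-carbon may migrate, so no regiochemical question arises.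

## Other disconnections considered

Alternative 1: The cut is C7–C8 with ring contraction. A thirteen-membered (E,E)-diallylic ether A1 is deprotonated at C8 by a lithium amide, and the [2,3]-Wittig shift forms C7–C8, breaks O–C13 and gives cyclodecenol A2.
- In its favour: the ten-membered ring arises by contracting an easier thirteen-membered ether. C7 and C8 are set together in one concerted step, and the C8 hydroxyl is where the lactone needs it. C4 can be bought as a stereocentre and carried through; on this point the alternative is better than the chosen plan, which spends steps 7 and 8 on C4. There is no bridge to excise, so it is better in atom economy.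
- Against it: A1 has two allylic α-oxy methylenes (C8 and C13) that can both be deprotonated. A2 still lacks both oxygens at C9 and C10, which would have to be added to the C9=C10 bond of a flexible ring. The isopropenyl methyl must be oxidised to the C12 acid. The absolute sense rests on a chiral base or on the remote C4 centre.
- Comparison: the chosen plan fixes C9 and C10 in a rigid transition state, whereas A2 postpones them. The sigmatropic step has closer precedent than a [6+4] with a methyl-bearing terminus, so the alternative is better on mechanism. The step count is judged about equal.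

Alternative 2: The cuts are C6–C7 and C11–C13. Silyl enol ether A4 (C1–C6) adds under Lewis acid to C7 of butenolide A3, anti to its C8 side chain, and the lactone silyl ketene acetal is trapped at C11 by an iminium salt to give A5.
- In its favour: C8 and C9 come from the chiral pool, so absolute configuration needs no auxiliary and no separation; this is better than the chosen plan. Anti addition to a 5-substituted butenolide is dependable. The C13 carbon arrives without a late strong base, which is better than step 16. The route is convergent.
- Against it: the ten-membered ring and the quaternary C10 carbinol remain to be made by macrocyclisation onto a C10 carbonyl, with weak control of C10. C4 is α to the ketone from the first step and is exposed to Lewis acid and base throughout. Enol ether formation must occur on the methyl side only.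
- Comparison: each bond-forming event is of a known type (equal or better), but ring closure and C10 are left for the end. The longest linear sequence could be shorter, but this gain is outweighed by the unsolved macrocyclisation.

Alternative 3: The cut is C8–C9. A one-electron reductant (low-valent titanium or divalent samarium) couples the two aldehydes of A6, closes the ring as a diol, and the C8 hydroxyl lactonises onto the C12 ester to give A7.
- In its favour: ring closure and both carbinols come in one step. C10 is fixed in the starting material, which is better than oxygen insertion at a hindered ketone. The two hydroxyls differentiate themselves by lactonisation, which equals the chosen plan. The endgame from A7 is short (better).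
- Against it: one of four diols must form in a ten-membered ring, with control only from C7 and C10. The C9 aldehyde is neopentyl and α-oxygenated, and the C8 aldehyde has an epimerisable α-centre. A6 needs a long linear synthesis with three isolated stereocentres.
- Comparison: the rigid bicycle of the chosen plan is judged the stronger control element for C7–C10. The step count is about equal.

Key step: step 6

Remark on the chemistry (assumption): target locants C1–C13 are kept for all intermediates and for their CIP descriptors, the one-carbon bridge is called the bridge carbon, and "bridge face" means the face of ring A or ring B on the side of the carbonyl bridge.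

## Route

Step 1
Reactants: 1 2,6-dimethylcyclohexanone
Product: 3 2,6-dimethylcycloheptan-1-one, via α-silyl ketone 2 (not isolated)
Conditions: TMSCHN2, BF3·OEt2, CH2Cl2, −78 to −30 °C; then 1 M HCl, THF
Reagents that add atoms: trimethylsilyldiazomethane, C[Si](C)(C)C=[N+]=[N-]
Why: Lewis-acid-promoted diazoalkane ring expansion (Tiffeneau–Demjanov type): addition to the carbonyl, then 1,2-shift of one of the two equivalent α-carbons with loss of N2. The α-silyl ketone 2 resists a second insertion and is protodesilylated on work-up; the methyl-bearing carbons become sp2 in step 2, so the diastereomer mixture does not matter.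

Step 2
Reactants: 3 2,6-dimethylcycloheptan-1-one
Product: 5 2,6-dimethyltropone, via cross-conjugated dienone 4 (not isolated)
Conditions: IBX (4.5 equiv), DMSO/fluorobenzene, 80 °C
Reagents that add atoms: none
Why: IBX dehydrogenation of a cyclic ketone, applied three times; this is the known cycloheptanone-to-tropone oxidation. The two α,β-desaturations give 4, and the vinylogous third one is driven by the stabilisation of the tropone.

Step 3
Reactants: 6 3-bromobut-3-en-1-ol
Product: 7 TBS ether of 3-bromobut-3-en-1-ol
Conditions: TBSCl, imidazole, CH2Cl2, 23 °C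
Reagents that add atoms: tert-butyldimethylsilyl chloride, CC(C)(C)[Si](C)(C)Cl
Why: Standard silylation of a primary alcohol; the vinyl bromide is inert.

Step 4
Reactants: 8 (R)-1-(4-methoxyphenyl)ethanol
Product: 11 ethynyl (R)-1-(4-methoxyphenyl)ethyl ether, via dichlorovinyl ether 9 (not isolated), via lithium alkynyl ether 10 (not isolated)
Conditions: KH, THF, 0 °C; Cl2C=CHCl, −50 to 23 °C; then n-BuLi (2.4 equiv), −78 to −40 °C; MeOH, −78 °C
Reagents that add atoms: trichloroethylene, ClC=C(Cl)Cl
Why: Ynol ether synthesis from trichloroethylene: the alkoxide adds to dichloroacetylene formed in situ (9), n-BuLi effects elimination and chlorine–lithium exchange (10), and protonation gives 11. The carbinol C–O bond is never broken, so the R configuration is kept.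

Step 5
Reactants: 11 ethynyl (R)-1-(4-methoxyphenyl)ethyl ether; 7 TBS ether of 3-bromobut-3-en-1-ol
Product: 13 (E)-1-[(R)-1-(4-methoxyphenyl)ethoxy]-3-[2-(TBS-oxy)ethyl]buta-1,3-diene, via alkenyl pinacol boronate 12 (not isolated)
Conditions: HBpin, (C5H5)2Zr(H)Cl (5 mol %), Et3N (cat.), CH2Cl2, 23 °C; then 7, Pd(PPh3)4 (5 mol %), K3PO4, THF/H2O, 50 °C
Reagents that add atoms: none
Why: Zirconium-catalysed syn hydroboration puts boron on the terminal carbon and gives the E-boronate 12. Suzuki–Miyaura coupling with the 2-bromoalkene retains this geometry, so the diene is formed as the E isomer only.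

Step 6
Reactants: 5 2,6-dimethyltropone; 13 (E)-1-[(R)-1-(4-methoxyphenyl)ethoxy]-3-[2-(TBS-oxy)ethyl]buta-1,3-diene
Product: 14 exo bicyclo[4.4.1]undeca-trien-11-one (5S,9R,10S) with the C9 arylethoxy group syn to the bridge
Conditions: 5 (1 equiv), 13 (1.5 equiv), toluene (1 M), BHT (cat.), K2CO3 (solid), 110 °C, sealed tube, 72 h; chromatographic removal of the facial diastereomer
Reagents that add atoms: none
Why: Proposed new method: a concerted, thermally allowed cycloaddition, suprafacial on the 6π tropone and on the 4π dienol ether (tropone LUMO, diene HOMO); the closest known reaction type is the thermal exo-selective [6+4] cycloaddition of tropone itself with (E)-1-acyloxy- and 1-silyloxybuta-1,3-dienes, extended here to a tropone terminus that bears a methyl group and to an auxiliary-bearing diene. The two σ-bonds C9–C10 and C5–C6 form in the same event, which closes ring B as a seven-membered ring through the bicyclic transition state and leaves the tropone ring as the seven-membered ring A, so the ten-membered perimeter arises without a medium-ring cyclisation. C5 and C10 are set as a cis pair by suprafacial addition across the tropone termini. C9 follows from the E enol ether geometry together with the exo transition state (C7–C8 under the carbonyl, oxygen outward), which places O9 syn to the bridge, the relationship that C9 and C10 have in 38. The absolute sense is set by the (R)-arylethyl group: with the enol ether s-trans and the carbinol C–H in its plane, the aryl group covers one diene face and 5 adds to the face of the methyl group; the two facial adducts are diastereomers, so the unwanted one can be removed by chromatography whatever the level of induction. Periselectivity over [4+2] rests on the antibonding secondary overlap of the endo mode and on a temperature low enough to avoid Cope equilibration. Regiochemistry rests on the large HOMO coefficient of the CH2 terminus, which bonds first to the unsubstituted, less hindered tropone α-carbon C5.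

Step 7
Reactants: 14 exo bicyclo[4.4.1]undeca-trien-11-one
Product: 16 ring A allylic alcohol (2R; OH on C2 on the bridge face; C3=C4 and C7=C8 kept), via C2 allylborane 15 (not isolated)
Conditions: Sia2BH (1.3 equiv, from BH3·THF and 2-methylbut-2-ene), THF, −10 °C; then NaOH, H2O2, 0 °C
Reagents that add atoms: hydrogen peroxide, OO
Why: Monohydroboration of a cyclic 1,3-diene with a hindered dialkylborane: boron adds to C2 of the cis-disubstituted C1=C2 bond (allylborane 15, remote from quaternary C10) on the bridge face, because the C10–C9 and C5–C6 bonds stand axial on the other face; oxidation with retention sets C2. Sia2BH does not touch the trisubstituted C3=C4 and C7=C8 bonds or the hindered ketone.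

Step 8
Reactants: 16 ring A allylic alcohol
Product: 19 Δ2-alkene with C4 set (4R; C2=C3, C7=C8), via sulfonyl hydrazine 17 (not isolated), via allyl diazene 18 (not isolated)
Conditions: 2-O2NC6H4SO2NHNH2, PPh3, DEAD, THF, −30 °C; then 23 °C
Reagents that add atoms: none
Why: Reductive 1,3-transposition of an allylic alcohol: Mitsunobu displacement by the sulfonyl hydrazide inverts C2 (17), loss of sulfinic acid gives the monoalkyl diazene 18, and its retro-ene loss of N2 delivers hydrogen to C4 suprafacially, on the ring B face. This sets C4 as R, which addition of hydrogen from the exposed bridge face could not do.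

Step 9
Reactants: 19 Δ2-alkene
Product: 20 bicyclic ketone with saturated ring A (4R,5S,9R,10S; C7=C8 kept)
Conditions: H2 (1 atm), RhCl(PPh3)3 (10 mol %), benzene/EtOH, 23 °C
Reagents that add atoms: none
Why: Homogeneous hydrogenation with RhCl(PPh3)3 reduces the cis-disubstituted C2=C3 bond and leaves the trisubstituted C7=C8 bond, the ketone and the benzylic ether; no stereocentre is formed.

Step 10
Reactants: 20 bicyclic ketone with saturated ring A
Product: 22 C8 alcohol (7S,8S; side chain and OH trans), via C8 alkylborane 21 (not isolated)
Conditions: BH3·THF (1.2 equiv), THF, 0 °C; then NaOH, H2O2, 0 °C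
Reagents that add atoms: hydrogen peroxide, OO
Why: Hydroboration–oxidation: boron goes to the less substituted C8 and hydrogen to C7, syn, on the face away from the carbonyl bridge (the bridge face is screened by C=O and the C10 methyl group). Oxidation with retention sets C8 and C7 in the trans, trans array with C9; an alkene is hydroborated faster than a hindered bridged ketone is reduced.

Step 11
Reactants: 22 C8 alcohol
Product: 23 C8,C12-diol
Conditions: HF·pyridine, pyridine/THF, 0 to 23 °C
Reagents that add atoms: none
Why: Buffered fluoride cleavage of the primary silyl ether; the ketone and the acid-sensitive arylethyl ether are unaffected.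

Step 12
Reactants: 23 C8,C12-diol
Product: 25 keto γ-lactone (trans-fused on ring B), via lactol 24 (not isolated)
Conditions: TEMPO (0.2 equiv), PhI(OAc)2 (2.5 equiv), CH2Cl2, 23 °C
Reagents that add atoms: none
Why: Oxoammonium-mediated oxidative lactonisation: the primary alcohol is oxidised selectively, the aldehyde is trapped by the C8 hydroxyl as lactol 24, and a second oxidation gives the γ-lactone. This ties up O8 before the bridge is opened.

Step 13
Reactants: 25 keto γ-lactone
Product: 26 bis-lactone (bridge now O10–C(=O)–C5)
Conditions: m-CPBA (3 equiv), NaHCO3, CH2Cl2, 23 to 40 °C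
Reagents that add atoms: 3-chloroperoxybenzoic acid, OOC(=O)c1cccc(Cl)c1
Why: Baeyer–Villiger oxidation: the fully substituted C10 migrates in preference to the secondary C5, with retention, so oxygen is inserted at C10 with its configuration unchanged. Bridged ketones are good substrates, no C=C bond is left to epoxidise, and the buffer protects the arylethyl ether.

Step 14
Reactants: 26 bis-lactone
Product: 28 ten-membered hydroxy acid (C10–OH, C5–CO2H, γ-lactone; 4R,5S,7S,8S,9R,10S), via dilithium dicarboxylate 27 (not isolated)
Conditions: LiOH, THF/H2O, 23 to 40 °C; then 1 M HCl to pH 3, 23 °C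
Reagents that add atoms: water, O
Why: Saponification opens both lactones (27). On acidification only the five-membered lactone re-forms, because closure onto O8 is far faster than re-closure of the eight-membered lactone of a tertiary alcohol; this frees the C10 hydroxyl and the C5 carboxylic acid.

Step 15
Reactants: 28 ten-membered hydroxy acid
Product: 31 C5 carbinol (both C5 epimers), via thiohydroxamate ester 29 (not isolated), via C5 hydroperoxide 30 (not isolated)
Conditions: N-hydroxypyridine-2-thione, DCC, DMAP (cat.), CH2Cl2, dark, 0 °C; then O2, t-BuSH, hν (tungsten lamp), toluene, 0 °C; then P(OMe)3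
Reagents that add atoms: oxygen, O=O
Why: Barton decarboxylation with oxygen trapping: the C5 radical from 29 is captured by O2, the thiol gives hydroperoxide 30, and phosphite reduces it to the alcohol. The C5 configuration is lost but is removed again in step 17, and C4 is not affected.

Step 16
Reactants: 31 C5 carbinol
Product: 34 α-methylene lactone (C5 carbinol), via Mannich base 32 (not isolated), via ammonium iodide 33 (not isolated)
Conditions: LiN(i-Pr)2 (3.5 equiv), THF, −78 °C; Me2N=CH2+ I−, −78 to 0 °C; then MeI, CH2Cl2/MeOH; then NaHCO3 aq, 23 °C
Reagents that add atoms: dimethyl(methylidene)ammonium iodide, C=[N+](C)C.[I-]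
Why: Mannich reaction of the lactone enolate (32), quaternisation (33) and base-induced elimination. C5 is still a carbinol, so no ketone enolate can form and C4 cannot epimerise; the alkoxides at C5 and C10 are spectators.

Step 17
Reactants: 34 α-methylene lactone
Product: 35 C5 ketone
Conditions: Dess–Martin periodinane, NaHCO3, CH2Cl2, 0 to 23 °C
Reagents that add atoms: none
Why: Dess–Martin oxidation of the secondary C5 carbinol; both epimers converge. The tertiary C10 hydroxyl, the enoate and the aryl ether are inert, and the buffered, non-basic medium keeps C4.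

Step 18
Reactants: 35 C5 ketone
Product: 36 C9 alcohol
Conditions: DDQ, CH2Cl2/pH 7 buffer (10:1), 0 to 23 °C
Reagents that add atoms: none
Why: Oxidative cleavage of the electron-rich 4-methoxy-α-methylbenzyl ether by DDQ (hydride abstraction, then hydrolysis of the oxocarbenium ion). The neutral conditions spare the methylene lactone and C4.

Step 19
Reactants: 36 C9 alcohol; 37 (R)-2-methylbutanoic acid
Product: 38 ineupatorolide A
Conditions: DCC, DMAP, CH2Cl2, 0 to 23 °C
Reagents that add atoms: none
Why: Steglich esterification: the secondary C9 hydroxyl is acylated and the tertiary C10 hydroxyl is not. Carbodiimide activation at low temperature avoids a ketene pathway, so the R centre of 37 and C4 are kept.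

## Compound list

1 | 2,6-dimethylcyclohexanone (cis/trans mixture) | CC1CCCC(C)C1=O | starting material
2 | 3,7-dimethyl-2-(trimethylsilyl)cycloheptan-1-one | CC1CCCC(C)C(=O)C1[Si](C)(C)C | intermediate (not isolated)
3 | 2,6-dimethylcycloheptan-1-one (diastereomer mixture) | CC1CCCC(C)C(=O)C1 | intermediate
4 | 2,6-dimethylcyclohepta-2,6-dien-1-one | CC1=CCCC(C)=CC1=O | intermediate (not isolated)
5 | 2,6-dimethyltropone | CC1=CC=CC(C)=CC1=O | intermediate
6 | 3-bromobut-3-en-1-ol | C=C(Br)CCO | starting material
7 | [(3-bromobut-3-en-1-yl)oxy](tert-butyl)dimethylsilane | C=C(Br)CCO[Si](C)(C)C(C)(C)C | intermediate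
8 | (R)-1-(4-methoxyphenyl)ethanol | C[C@@H](O)c1ccc(OC)cc1 | starting material
9 | (E)-1,2-dichlorovinyl (R)-1-(4-methoxyphenyl)ethyl ether | Cl/C=C(/Cl)O[C@H](C)c1ccc(OC)cc1 | intermediate (not isolated)
10 | lithium 2-[(R)-1-(4-methoxyphenyl)ethoxy]ethynide | [Li]C#CO[C@H](C)c1ccc(OC)cc1 | intermediate (not isolated)
11 | ethynyl (R)-1-(4-methoxyphenyl)ethyl ether | C#CO[C@H](C)c1ccc(OC)cc1 | intermediate
12 | 2-[(E)-2-{[(R)-1-(4-methoxyphenyl)ethyl]oxy}ethenyl]-4,4,5,5-tetramethyl-1,3,2-dioxaborolane | CC1(C)OB(/C=C/O[C@H](C)c2ccc(OC)cc2)OC1(C)C | intermediate (not isolated)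
13 | (E)-1-[(R)-1-(4-methoxyphenyl)ethoxy]-3-[2-(tert-butyldimethylsilyloxy)ethyl]buta-1,3-diene | C=C(CCO[Si](C)(C)C(C)(C)C)/C=C/O[C@H](C)c1ccc(OC)cc1 | intermediate
14 | exo [6+4] adduct: bicyclo[4.4.1]undeca-trien-11-one with C1=C2, C3=C4, C7=C8, methyl on C4 and C10, arylethoxy on C9, silyloxyethyl on C7 (5S,9R,10S) | O=C1[C@]2(C)[C@H](O[C@H](C)c3ccc(OC)cc3)C=C(CCO[Si](C)(C)C(C)(C)C)C[C@H]1C(C)=CC=C2 | intermediate
15 | C2 bis(3-methylbutan-2-yl)boryl derivative of 14 (H on C1, boron on C2, bridge face) | O=C1[C@]2(C)[C@H](O[C@H](C)c3ccc(OC)cc3)C=C(CCO[Si](C)(C)C(C)(C)C)C[C@H]1C(C)=C[C@H](B(C(C)C(C)C)C(C)C(C)C)C2 | intermediate (not isolated)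
16 | ring A allylic alcohol (2R, OH on the bridge face; C3=C4, C7=C8) | O=C1[C@]2(C)[C@H](O[C@H](C)c3ccc(OC)cc3)C=C(CCO[Si](C)(C)C(C)(C)C)C[C@H]1C(C)=C[C@H](O)C2 | intermediate
17 | C2 N-amino-N-(2-nitrobenzenesulfonyl)amine (C2 inverted, nitrogen on the ring B face) | O=C1[C@]2(C)[C@H](O[C@H](C)c3ccc(OC)cc3)C=C(CCO[Si](C)(C)C(C)(C)C)C[C@H]1C(C)=C[C@@H](N(N)S(=O)(=O)c4ccccc4[N+](=O)[O-])C2 | intermediate (not isolated)
18 | C2 allyl diazene | O=C1[C@]2(C)[C@H](O[C@H](C)c3ccc(OC)cc3)C=C(CCO[Si](C)(C)C(C)(C)C)C[C@H]1C(C)=C[C@@H](N=N)C2 | intermediate (not isolated)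
19 | Δ2-alkene (4R,5S,9R,10S; C2=C3, C7=C8) | O=C1[C@]2(C)[C@H](O[C@H](C)c3ccc(OC)cc3)C=C(CCO[Si](C)(C)C(C)(C)C)C[C@H]1[C@H](C)C=CC2 | intermediate
20 | bicyclic ketone with saturated ring A (4R,5S,9R,10S; C7=C8) | O=C1[C@]2(C)[C@H](O[C@H](C)c3ccc(OC)cc3)C=C(CCO[Si](C)(C)C(C)(C)C)C[C@H]1[C@H](C)CCC2 | intermediate
21 | C8 alkylborane (B on C8 and H on C7, both anti to the bridge) | O=C1[C@]2(C)[C@H](O[C@H](C)c3ccc(OC)cc3)[C@@H](B)[C@H](CCO[Si](C)(C)C(C)(C)C)C[C@H]1[C@H](C)CCC2 | intermediate (not isolated)
22 | C8 alcohol (4R,5S,7S,8S,10S; C9 as in 14) | O=C1[C@]2(C)[C@H](O[C@H](C)c3ccc(OC)cc3)[C@@H](O)[C@H](CCO[Si](C)(C)C(C)(C)C)C[C@H]1[C@H](C)CCC2 | intermediate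
23 | C8,C12-diol | O=C1[C@]2(C)[C@H](O[C@H](C)c3ccc(OC)cc3)[C@@H](O)[C@H](CCO)C[C@H]1[C@H](C)CCC2 | intermediate
24 | γ-lactol (C12 anomers) | O=C1[C@]2(C)[C@H](O[C@H](C)c3ccc(OC)cc3)[C@H]4OC(O)C[C@@H]4C[C@H]1[C@H](C)CCC2 | intermediate (not isolated)
25 | keto γ-lactone (8,12-olide, trans-fused on ring B) | O=C1[C@]2(C)[C@H](O[C@H](C)c3ccc(OC)cc3)[C@H]4OC(=O)C[C@@H]4C[C@H]1[C@H](C)CCC2 | intermediate
26 | bis-lactone (O10–C(=O)–C5 bridge and 8,12-olide; 4R,5S,7S,8S,9R,10S) | O=C1O[C@]2(C)[C@H](O[C@H](C)c3ccc(OC)cc3)[C@H]4OC(=O)C[C@@H]4C[C@H]1[C@H](C)CCC2 | intermediate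
27 | dilithium salt of the ten-membered 8,10-dihydroxy diacid | [Li+].[Li+].O[C@@H]1[C@@H](O[C@H](C)c2ccc(OC)cc2)[C@@](C)(O)CCC[C@@H](C)[C@@H](C([O-])=O)C[C@H]1CC([O-])=O | intermediate (not isolated)
28 | ten-membered hydroxy acid (8,12-olide, C10–OH, C5–CO2H; 4R,5S,7S,8S,9R,10S) | O=C1O[C@@H]2[C@@H](O[C@H](C)c3ccc(OC)cc3)[C@@](C)(O)CCC[C@@H](C)[C@@H](C(=O)O)C[C@H]2C1 | intermediate
29 | 2-thioxopyridin-1(2H)-yl ester of 28 | O=C1O[C@@H]2[C@@H](O[C@H](C)c3ccc(OC)cc3)[C@@](C)(O)CCC[C@@H](C)[C@@H](C(=O)ON4C=CC=CC4=S)C[C@H]2C1 | intermediate (not isolated)
30 | C5 hydroperoxide (C5 epimers) | O=C1O[C@@H]2[C@@H](O[C@H](C)c3ccc(OC)cc3)[C@@](C)(O)CCC[C@@H](C)C(OO)C[C@H]2C1 | intermediate (not isolated)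
31 | C5 carbinol (C5 epimers; 4R,7S,8S,9R,10S) | O=C1O[C@@H]2[C@@H](O[C@H](C)c3ccc(OC)cc3)[C@@](C)(O)CCC[C@@H](C)C(O)C[C@H]2C1 | intermediate
32 | C11 (dimethylamino)methyl lactone (C5 and C11 epimers) | O=C1O[C@@H]2[C@@H](O[C@H](C)c3ccc(OC)cc3)[C@@](C)(O)CCC[C@@H](C)C(O)C[C@H]2C1CN(C)C | intermediate (not isolated)
33 | C11 (trimethylammonio)methyl lactone iodide | O=C1O[C@@H]2[C@@H](O[C@H](C)c3ccc(OC)cc3)[C@@](C)(O)CCC[C@@H](C)C(O)C[C@H]2C1C[N+](C)(C)C.[I-] | intermediate (not isolated)
34 | α-methylene lactone with C5 carbinol (C5 epimers) | C=C1C(=O)O[C@@H]2[C@@H](O[C@H](C)c3ccc(OC)cc3)[C@@](C)(O)CCC[C@@H](C)C(O)C[C@@H]12 | intermediate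
35 | O9-arylethyl ether of the C5 ketone (4R,7S,8S,9R,10S) | C=C1C(=O)O[C@@H]2[C@@H](O[C@H](C)c3ccc(OC)cc3)[C@@](C)(O)CCC[C@@H](C)C(=O)C[C@@H]12 | intermediate
36 | 9-deacyl ineupatorolide A (C9 alcohol; 4R,7S,8S,9R,10S) | C=C1C(=O)O[C@@H]2[C@@H](O)[C@@](C)(O)CCC[C@@H](C)C(=O)C[C@@H]12 | intermediate
37 | (R)-2-methylbutanoic acid | CC[C@@H](C)C(=O)O | starting material
38 | ineupatorolide A (4R,7S,8S,9R,10S; ester 2R) | C=C1C(=O)O[C@@H]2[C@@H](OC(=O)[C@H](C)CC)[C@@](C)(O)CCC[C@@H](C)C(=O)C[C@@H]12 | target

## Step count and least certain steps

Total: 19 steps. Longest linear sequence: 16 steps (steps 4–19 from 8; equally steps 1, 2 and 6–19 from 1).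

Step 6 (key step, labelled).
- What may go wrong: bond formation at the methyl-bearing tropone terminus creates a quaternary centre beside an alkoxy carbon and may be slow, so that [4+2] pathways, Cope equilibration on long heating, or polymerisation and hydrolysis of the dienol ether overtake it. Facial induction by the carbinol centre may be weak or of the opposite sense, which shifts the burden to the separation.
- Fallback (known chemistry, oxyallyl cation [4+3] cycloaddition of an α,α′-dibromo ketone with a 1,3-diene): it sets out from 3 and 13. Dibromination of 3 (Br2, AcOH/CH2Cl2) gives 2,7-dibromo-2,6-dimethylcycloheptan-1-one F1. Reductive ionisation of F1 with Fe2(CO)9 (benzene, 60 °C) in the presence of 13 generates the cyclic oxyallyl cation, whose termini take up the diene (CH2 terminus at the unsubstituted carbon), expected on the face anti to the neighbouring C4 methyl group. After separation of isomers this gives 20 directly. The fallback comes back to the route at 20, and steps 7–9 fall away.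

Step 7.
- What may go wrong: boron may add at C1 instead of C2, or the 1,3-boron shift and protonolysis of the allylborane may proceed before oxidation; either erodes the regio- and stereochemical definition of C2.
- Fallback: it sets out from 14. Palladium-catalysed hydrosilylation of the diene (HSiCl3, [PdCl(C3H5)]2/PPh3; then EtOH, Et3N) adds H to C1 and silicon to C2 from the same bridge face and gives the C2 triethoxysilane F2. Tamao–Fleming oxidation (H2O2, KF, KHCO3) with retention returns to the route at 16.

Step 8.
- What may go wrong: the Mitsunobu displacement must enter C2 from the more hindered ring B face; elimination to the diene or incomplete inversion would lower the stereochemical purity at C4.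
- Fallback: it sets out from 16. Oxidation (MnO2) gives the ring A enone F3, and condensation with TsNHNH2 gives the tosylhydrazone F4. Catecholborane delivers hydride to C2 from the open bridge face, and warming with NaOAc·3H2O releases sulfinate and N2 with hydrogen transfer to C4 on the ring B face (alkene-transposing hydrazone reduction). The fallback comes back to the route at 19.

Step 10.
- What may go wrong: borane may reduce the bridge ketone in competition with hydroboration, and coordination to the C9 ether oxygen may erode the facial preference.
- Fallback: it sets out from 20. Excess BH3·THF followed by NaOH/H2O2 is used on purpose and gives the C8 alcohol with the bridge reduced to a carbinol, F5. HF·pyridine gives triol F6, and TEMPO/PhI(OAc)2 lactonises the primary alcohol onto O8 to give the hydroxy lactone F7. Dess–Martin oxidation of the remaining bridge carbinol returns to the route at 25.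

Step 15.
- What may go wrong: the C5 radical in the ten-membered ring may abstract a transannular hydrogen (the α-oxy C9–H is within reach) or be reduced by the thiol before oxygen trapping.
- Fallback (two-electron chemistry): it sets out from 28. BH3·SMe2 reduces the acid selectively in the presence of the lactone to the primary alcohol F8, and Dess–Martin oxidation gives the aldehyde F9. Baeyer–Villiger oxidation of this α-branched aldehyde (m-CPBA, NaHCO3) gives the C5 formate F10 with retention, and mild methanolysis (KHCO3, MeOH) returns to the route at 31 as a single C5 epimer.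

## Further compounds

F1 | step 6 | 2,7-dibromo-2,6-dimethylcycloheptan-1-one | CC1CCCC(C)(Br)C(=O)C1Br
F2 | step 7 | C2 triethoxysilyl derivative of 14 (H on C1, silicon on C2, bridge face) | O=C1[C@]2(C)[C@H](O[C@H](C)c3ccc(OC)cc3)C=C(CCO[Si](C)(C)C(C)(C)C)C[C@H]1C(C)=C[C@H]([Si](OCC)(OCC)OCC)C2
F3 | step 8 | ring A enone (C2 ketone, C3=C4) | O=C1[C@]2(C)[C@H](O[C@H](C)c3ccc(OC)cc3)C=C(CCO[Si](C)(C)C(C)(C)C)C[C@H]1C(C)=CC(=O)C2
F4 | step 8 | C2 tosylhydrazone of F3 | O=C1[C@]2(C)[C@H](O[C@H](C)c3ccc(OC)cc3)C=C(CCO[Si](C)(C)C(C)(C)C)C[C@H]1C(C)=CC(=NNS(=O)(=O)c4ccc(C)cc4)C2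
F5 | step 10 | C8 alcohol with the bridge reduced to a carbinol (bridge epimers) | OC1[C@]2(C)[C@H](O[C@H](C)c3ccc(OC)cc3)[C@@H](O)[C@H](CCO[Si](C)(C)C(C)(C)C)C[C@H]1[C@H](C)CCC2
F6 | step 10 | bridge carbinol C8,C12-triol | OC1[C@]2(C)[C@H](O[C@H](C)c3ccc(OC)cc3)[C@@H](O)[C@H](CCO)C[C@H]1[C@H](C)CCC2
F7 | step 10 | bridge carbinol γ-lactone | OC1[C@]2(C)[C@H](O[C@H](C)c3ccc(OC)cc3)[C@H]4OC(=O)C[C@@H]4C[C@H]1[C@H](C)CCC2
F8 | step 15 | C5 hydroxymethyl lactone | O=C1O[C@@H]2[C@@H](O[C@H](C)c3ccc(OC)cc3)[C@@](C)(O)CCC[C@@H](C)[C@@H](CO)C[C@H]2C1
F9 | step 15 | C5 formyl lactone | O=C1O[C@@H]2[C@@H](O[C@H](C)c3ccc(OC)cc3)[C@@](C)(O)CCC[C@@H](C)[C@@H](C=O)C[C@H]2C1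
F10 | step 15 | C5 formate | O=C1O[C@@H]2[C@@H](O[C@H](C)c3ccc(OC)cc3)[C@@](C)(O)CCC[C@@H](C)[C@@H](OC=O)C[C@H]2C1
A1 | alternative 1 | thirteen-membered (E,E)-diallylic ether with C5 dioxolane | C[C@@H]1CCC/C(C)=C/COC/C(C)=C/CC12OCCO2
A2 | alternative 1 | cyclodecenol with C8 hydroxyl, C7 2-propenyl and (E)-C9=C10 | C[C@@H]1CCC/C(C)=C/[C@@H](O)[C@H](C(C)=C)CC12OCCO2
A3 | alternative 2 | 5-substituted butenolide carrying C8–C10 (O9 4-methoxybenzyl, O10 TBS) | O=C1O[C@H]([C@@H](OCc2ccc(OC)cc2)CO[Si](C)(C)C(C)(C)C)C=C1
A4 | alternative 2 | trimethylsilyl enol ether of the C1–C6 methyl ketone | C=C(O[Si](C)(C)C)[C@H](C)CC#C[Si](C)(C)C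
A5 | alternative 2 | trans,trans aminomethyl lactone joining both fragments | CN(C)C[C@@H]1C(=O)O[C@H]([C@@H](OCc2ccc(OC)cc2)CO[Si](C)(C)C(C)(C)C)[C@H]1CC(=O)[C@H](C)CC#C[Si](C)(C)C
A6 | alternative 3 | acyclic C8,C9-dialdehyde with C12 methyl ester, C5 dioxolane and O10 triethylsilyl | O=C[C@@](C)(O[Si](CC)(CC)CC)CCC[C@@H](C)C1(OCCO1)C[C@@H](CC(=O)OC)C=O
A7 | alternative 3 | trans-fused hydroxy lactone on the ten-membered ring | O=C1O[C@@H]2[C@@H](O)[C@@](C)(O[Si](CC)(CC)CC)CCC[C@@H](C)C3(OCCO3)C[C@H]2C1
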